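Ring B of the cis-decalin is made in one flask from three pieces (drimane numbering: ring A C1–C5 and C10, ring B C5–C10, C11 the benzylidene carbon). The kinetic lithium dienolate of an achiral 1-propanoyl-3,3-dimethylcyclohexene (C8–C9–C10–C5) adds to one enantiomer of p-tolyl vinyl sulfoxide (C6–C7), forming C7–C8; the carbanion closes onto C5, forming C5–C6, and iodomethane quaternises C10 syn to C5–H (cis fusion). This double Michael annulation exploits the bare C6–C7 edge of ring B between C5–H and C8, and the sp2 carbon C9, which as a ketone activates C8, C5 and C10 in turn. The precursor holds ring A only; the arene is joined later through C11.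

Key step: step 3

Remark 1: explanations use drimane numbering (C4 gem-dimethyl carbon, C5 and C10 ring-fusion carbons, C8 the CH(CH3) carbon, C9 between C8 and C10, C11 exocyclic); compound names use IUPAC locants.
Remark 2: which face of C5 the sulfinyl group favours in step 3 is not known in advance; the route carries on the (4aR,8aS) series, the other series being a separable diastereomer, and the sulfoxide enantiomer that makes the wanted series prevail is chosen by trial.

Step 1
Reactants: 1 3-methylcyclohex-2-en-1-one
Product: 2 3,3-dimethylcyclohex-1-en-1-yl trifluoromethanesulfonate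
Conditions: Me2CuLi (from MeLi and CuI), Et2O, −20 °C; then PhNTf2, THF, 0 to 20 °C
Reagents that add atoms: lithium dimethylcuprate [Li+].C[Cu-]C; N-phenylbis(trifluoromethanesulfonimide) O=S(=O)(N(c1ccccc1)S(=O)(=O)C(F)(F)F)C(F)(F)F
Why: Conjugate addition of the Gilman cuprate builds the gem-dimethyl carbon and leaves an enolate whose double bond points toward that new quaternary carbon, and O-triflation of this regiodefined enolate fixes the alkene position (cuprate addition–enolate triflation).

Step 2
Reactants: 2 3,3-dimethylcyclohex-1-en-1-yl trifluoromethanesulfonate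
Product: 3 1-(3,3-dimethylcyclohex-1-en-1-yl)propan-1-one
Conditions: Pd(PPh3)4 (cat.), CO (3 atm), Et4Sn, LiCl, THF, 65 °C
Reagents that add atoms: carbon monoxide [C-]#[O+]; tetraethylstannane CC[Sn](CC)(CC)CC
Why: Stille carbonylative cross-coupling, in which oxidative addition of the vinyl triflate to zerovalent palladium, CO insertion, ethyl transfer from tin and reductive elimination give the ethyl alkenyl ketone without moving the double bond.

Step 3
Reactants: 3 1-(3,3-dimethylcyclohex-1-en-1-yl)propan-1-one; 4 p-tolyl vinyl sulfoxide (enantiomer as required for the 4aR,8aS series)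
Product: 7 (2R,4R,4aR,8aS)-2,5,5,8a-tetramethyl-4-[(4-methylphenyl)sulfinyl]octahydronaphthalen-1(2H)-one, via lithium dienolate 5 (not isolated), via bicyclic lithium enolate 6 (not isolated)
Conditions: LiN(i-Pr)2, THF, −78 °C; 4, −78 to −40 °C; then MeI, DMPU, −78 to 0 °C; chromatography
Reagents that add atoms: iodomethane CI
Why: LiN(i-Pr)2 removes a proton from the ethyl CH2, the only enolisable site because the γ-carbon C4 is quaternary, to give the cross-conjugated Z-dienolate 5, whose C8 adds to the vinyl sulfoxide (C7–C8), after which the lithium-chelated α-sulfinyl carbanion at C6 adds to C5 of the regenerated enone (C5–C6) and leaves the C9–C10 enolate 6, which iodomethane alkylates at C10. This is the double Michael (anionic formal [4+2]) annulation known for kinetic enone dienolates with vinyl sulfoxides, vinyl sulfones and acrylates, combined with ordinary C-alkylation of the enolate it leaves. Ring B closes by a 6-endo-trig intramolecular conjugate addition, the alternative 1,2-addition to C9 being excluded because it would give a four-membered ring. C5 is set in the ring closure, its face chosen by the sulfinyl stereocentre through the chelated carbanion, with the other C5 series removed as a diastereomer by chromatography; C10 is set by methylation syn to C5–H, because the opposite face is blocked by the axial C4 methyl group 1,3 to C10, which reinforces the usual cis preference of angular alkylation of 1-decalone enolates. C8 forms with its methyl trans to C5–H in the boat-like closure and C6 carries sulfur, and neither matters because step 4 equilibrates C8 and removes sulfur. The step needs C- over O-methylation and attack at C10 and not at C8, which the regiodefined tetrasubstituted enolate, excess iodomethane and DMPU at low temperature secure before the enolate can equilibrate.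

Step 4
Reactants: 7 (2R,4R,4aR,8aS)-2,5,5,8a-tetramethyl-4-[(4-methylphenyl)sulfinyl]octahydronaphthalen-1(2H)-one
Product: 9 (2S,4aR,8aS)-2,5,5,8a-tetramethyloctahydronaphthalen-1(2H)-one, via 2-epi ketone 8 (not isolated)
Conditions: Raney Ni (W-2), acetone–EtOH, 60 °C; filter; then NaOEt (cat.), EtOH, 25 °C
Reagents that add atoms: none
Why: Raney Ni desulfurisation cleaves both C–S bonds without reducing the hindered ketone, and ethoxide then epimerises C8, the only enolisable stereocentre, to the thermodynamic ketone 9, in which both ring B methyl groups are equatorial while ring A is held by an axial C1 and an equatorial C4, whereas 8 must either put its C8 methyl 1,3-diaxial to C1 or turn the gem-dimethyl carbon C4 axial.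

Step 5
Reactants: 9 (2S,4aR,8aS)-2,5,5,8a-tetramethyloctahydronaphthalen-1(2H)-one
Product: 10 (2S,4aR,8aS)-2,5,5,8a-tetramethyl-1-methylidenedecahydronaphthalene
Conditions: Cp2TiMe2, toluene, 70 °C, dark
Reagents that add atoms: dimethyltitanocene [CH3-].[CH3-].[Ti+4].c1cc[cH-]c1.c1cc[cH-]c1
Why: Petasis methylenation, in which Cp2Ti=CH2 formed on heating converts the hindered, enolisable ketone into the exocyclic alkene by [2+2] cycloaddition and cycloreversion under non-basic conditions, so C8 is not disturbed.

Step 6
Reactants: 10 (2S,4aR,8aS)-2,5,5,8a-tetramethyl-1-methylidenedecahydronaphthalene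
Product: 11 [(1R,2S,4aR,8aS)-2,5,5,8a-tetramethyldecahydronaphthalen-1-yl]methanol
Conditions: BH3·THF, THF, 0 to 20 °C; then NaOH, H2O2, H2O, 0 to 40 °C
Reagents that add atoms: hydrogen peroxide OO
Why: Hydroboration–oxidation places boron on the terminal carbon C11 and delivers hydrogen to C9 from the ring B face opposite the axial C1 methylene, giving the equatorial CH2OH group, and the C9 centre is in any case destroyed in step 12.

Step 7
Reactants: 11 [(1R,2S,4aR,8aS)-2,5,5,8a-tetramethyldecahydronaphthalen-1-yl]methanol
Product: 12 (1R,2S,4aR,8aS)-2,5,5,8a-tetramethyldecahydronaphthalene-1-carbaldehyde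
Conditions: Dess–Martin periodinane, CH2Cl2, 20 °C
Reagents that add atoms: none
Why: Dess–Martin oxidation takes the primary alcohol to the aldehyde under mild conditions that leave C8 untouched.

Step 8
Reactants: 13 2-hydroxy-4,5-dimethoxybenzaldehyde
Product: 14 3-bromo-2-hydroxy-4,5-dimethoxybenzaldehyde
Conditions: Br2, NaOAc, AcOH, 15 °C
Reagents that add atoms: bromine BrBr
Why: Electrophilic aromatic bromination goes ortho to the free phenol at C3, the only open position activated by both the hydroxyl and a methoxy group, since the para position is occupied.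

Step 9
Reactants: 14 3-bromo-2-hydroxy-4,5-dimethoxybenzaldehyde
Product: 15 3-bromo-2,4,5-trihydroxybenzaldehyde
Conditions: BBr3, CH2Cl2, −78 to 0 °C; then H2O; handled under argon
Reagents that add atoms: none
Why: BBr3 ether cleavage (boron complexation, bromide attack on methyl) frees both methyl-protected phenols and leaves the aryl bromide and the aldehyde intact.

Step 10
Reactants: 15 3-bromo-2,4,5-trihydroxybenzaldehyde
Product: 16 3-bromo-2,4,5-tris(prop-2-en-1-yloxy)benzaldehyde
Conditions: allyl bromide, K2CO3, DMF, 50 °C, degassed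
Reagents that add atoms: allyl bromide C=CCBr
Why: Williamson etherification of the three phenoxides installs allyl groups that tolerate aryllithium chemistry at low temperature and are later removed under neutral palladium catalysis.

Step 11
Reactants: 16 3-bromo-2,4,5-tris(prop-2-en-1-yloxy)benzaldehyde; 12 (1R,2S,4aR,8aS)-2,5,5,8a-tetramethyldecahydronaphthalene-1-carbaldehyde
Product: 19 3-{hydroxy[(1R,2S,4aR,8aS)-2,5,5,8a-tetramethyldecahydronaphthalen-1-yl]methyl}-2,4,5-tris(prop-2-en-1-yloxy)benzaldehyde (both carbinol epimers), via lithium α-amino alkoxide 17 (not isolated), via aryllithium 18 (not isolated)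
Conditions: LiN(Me)CH2CH2NMe2 (from the amine and n-BuLi), THF, −20 °C; n-BuLi, −78 °C; then 12, −78 to −20 °C; aq NH4Cl
Reagents that add atoms: none
Why: In situ protection of the aryl aldehyde as its lithium α-amino alkoxide, bromine–lithium exchange and 1,2-addition of the aryllithium to the α-branched aldehyde 12 join the two fragments at C11, whose configuration is irrelevant because both epimers converge in step 12.

Step 12
Reactants: 19 3-{hydroxy[(1R,2S,4aR,8aS)-2,5,5,8a-tetramethyldecahydronaphthalen-1-yl]methyl}-2,4,5-tris(prop-2-en-1-yloxy)benzaldehyde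
Product: 21 3-{(E)-[(2S,4aR,8aS)-2,5,5,8a-tetramethyloctahydronaphthalen-1(2H)-ylidene]methyl}-2,4,5-tris(prop-2-en-1-yloxy)benzaldehyde, via benzylic mesylate 20 (not isolated)
Conditions: MsCl, Et3N, CH2Cl2, −10 °C; then DBU, 20 to 40 °C
Reagents that add atoms: none
Why: Sulfonylation–elimination (dehydration) of the easily ionised, doubly ortho-oxygenated benzylic mesylate can only remove the C9 proton, and should give the E alkene because the aryl group avoids the quaternary C10, whose methyl and C1 substituents both flank that side, and settles next to C8.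

Step 13
Reactants: 21 3-{(E)-[(2S,4aR,8aS)-2,5,5,8a-tetramethyloctahydronaphthalen-1(2H)-ylidene]methyl}-2,4,5-tris(prop-2-en-1-yloxy)benzaldehyde
Product: 22 2,4,5-trihydroxy-3-{(E)-[(2S,4aR,8aS)-2,5,5,8a-tetramethyloctahydronaphthalen-1(2H)-ylidene]methyl}benzaldehyde
Conditions: Pd(PPh3)4 (cat.), morpholine, THF, 20 °C, degassed
Reagents that add atoms: none
Why: Tsuji–Trost deallylation, in which zerovalent palladium ionises the three aryl allyl ethers to π-allyl complexes that morpholine captures, is a neutral method that spares the aldehyde and the acid-sensitive ortho-hydroxystyrene.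

Compound list
1 | 3-methylcyclohex-2-en-1-one | CC1=CC(=O)CCC1 | starting material
2 | 3,3-dimethylcyclohex-1-en-1-yl trifluoromethanesulfonate | CC1(C)CCCC(OS(=O)(=O)C(F)(F)F)=C1 | intermediate
3 | 1-(3,3-dimethylcyclohex-1-en-1-yl)propan-1-one | CCC(=O)C1=CC(C)(C)CCC1 | intermediate
4 | 1-(ethenesulfinyl)-4-methylbenzene (p-tolyl vinyl sulfoxide; one enantiomer, sulfur drawn without its configuration here and in 6 and 7) | C=CS(=O)c1ccc(C)cc1 | starting material
5 | lithium (1Z)-1-(3,3-dimethylcyclohex-1-en-1-yl)prop-1-en-1-olate | [Li+].C/C=C(\[O-])C1=CC(C)(C)CCC1 | intermediate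
6 | lithium (2R,4R,4aR)-2,5,5-trimethyl-4-[(4-methylphenyl)sulfinyl]-2,3,4,4a,5,6,7,8-octahydronaphthalen-1-olate | [Li+].C[C@@H]1C[C@@H](S(=O)c3ccc(C)cc3)[C@@H]2C(C)(C)CCCC2=C1[O-] | intermediate
7 | (2R,4R,4aR,8aS)-2,5,5,8a-tetramethyl-4-[(4-methylphenyl)sulfinyl]octahydronaphthalen-1(2H)-one | C[C@@H]1C[C@@H](S(=O)c3ccc(C)cc3)[C@@H]2C(C)(C)CCC[C@]2(C)C1=O | intermediate
8 | (2R,4aR,8aS)-2,5,5,8a-tetramethyloctahydronaphthalen-1(2H)-one | C[C@@H]1CC[C@@H]2C(C)(C)CCC[C@]2(C)C1=O | intermediate
9 | (2S,4aR,8aS)-2,5,5,8a-tetramethyloctahydronaphthalen-1(2H)-one | C[C@H]1CC[C@@H]2C(C)(C)CCC[C@]2(C)C1=O | intermediate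
10 | (2S,4aR,8aS)-2,5,5,8a-tetramethyl-1-methylidenedecahydronaphthalene | C[C@H]1CC[C@@H]2C(C)(C)CCC[C@]2(C)C1=C | intermediate
11 | [(1R,2S,4aR,8aS)-2,5,5,8a-tetramethyldecahydronaphthalen-1-yl]methanol | C[C@H]1CC[C@@H]2C(C)(C)CCC[C@]2(C)[C@@H]1CO | intermediate
12 | (1R,2S,4aR,8aS)-2,5,5,8a-tetramethyldecahydronaphthalene-1-carbaldehyde | C[C@H]1CC[C@@H]2C(C)(C)CCC[C@]2(C)[C@@H]1C=O | intermediate
13 | 2-hydroxy-4,5-dimethoxybenzaldehyde | COc1cc(O)c(C=O)cc1OC | starting material
14 | 3-bromo-2-hydroxy-4,5-dimethoxybenzaldehyde | COc1cc(C=O)c(O)c(Br)c1OC | intermediate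
15 | 3-bromo-2,4,5-trihydroxybenzaldehyde | O=Cc1cc(O)c(O)c(Br)c1O | intermediate
16 | 3-bromo-2,4,5-tris(prop-2-en-1-yloxy)benzaldehyde | O=Cc1cc(OCC=C)c(OCC=C)c(Br)c1OCC=C | intermediate
17 | lithium [3-bromo-2,4,5-tris(prop-2-en-1-yloxy)phenyl]{[2-(dimethylamino)ethyl](methyl)amino}methanolate | [Li+].[O-]C(N(C)CCN(C)C)c1cc(OCC=C)c(OCC=C)c(Br)c1OCC=C | intermediate
18 | lithium {[2-(dimethylamino)ethyl](methyl)amino}[3-lithio-2,4,5-tris(prop-2-en-1-yloxy)phenyl]methanolate | [Li+].[O-]C(N(C)CCN(C)C)c1cc(OCC=C)c(OCC=C)c([Li])c1OCC=C | intermediate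
19 | 3-{hydroxy[(1R,2S,4aR,8aS)-2,5,5,8a-tetramethyldecahydronaphthalen-1-yl]methyl}-2,4,5-tris(prop-2-en-1-yloxy)benzaldehyde (carbinol carbon: both epimers) | C[C@H]1CC[C@@H]2C(C)(C)CCC[C@]2(C)[C@@H]1C(O)c1c(OCC=C)c(OCC=C)cc(C=O)c1OCC=C | intermediate
20 | [3-formyl-2,5,6-tris(prop-2-en-1-yloxy)phenyl][(1R,2S,4aR,8aS)-2,5,5,8a-tetramethyldecahydronaphthalen-1-yl]methyl methanesulfonate (both epimers) | C[C@H]1CC[C@@H]2C(C)(C)CCC[C@]2(C)[C@@H]1C(OS(C)(=O)=O)c1c(OCC=C)c(OCC=C)cc(C=O)c1OCC=C | intermediate
21 | 3-{(E)-[(2S,4aR,8aS)-2,5,5,8a-tetramethyloctahydronaphthalen-1(2H)-ylidene]methyl}-2,4,5-tris(prop-2-en-1-yloxy)benzaldehyde | C[C@H]1CC[C@@H]2C(C)(C)CCC[C@]2(C)/C1=C/c1c(OCC=C)c(OCC=C)cc(C=O)c1OCC=C | intermediate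
22 | 2,4,5-trihydroxy-3-{(E)-[(2S,4aR,8aS)-2,5,5,8a-tetramethyloctahydronaphthalen-1(2H)-ylidene]methyl}benzaldehyde | C[C@H]1CC[C@@H]2C(C)(C)CCC[C@]2(C)/C1=C/c1c(O)c(O)cc(C=O)c1O | target

Total step count: 13. Longest linear sequence: 10 steps (steps 1–7 and 11–13).

Steps most likely to fail

Step 3. What may go wrong: proton transfer from C8–H to the strongly basic α-sulfinyl carbanion before it can close the ring, and weak face selection at C5 that makes the diastereomer separation inefficient. The fallback sets out from 3 and returns at 11. The same dienolate is combined with phenyl vinyl sulfone, whose α-sulfonyl carbanion is less basic, and iodomethane to give the racemic sulfonyl ketone F1. Mg in MeOH removes the sulfone and equilibrates C8 to give racemic 9, which is taken through steps 5 and 6. The racemic alcohol is esterified with (S)-2-methoxy-2-phenylacetic acid (DCC, DMAP), the diastereomeric esters are separated to give the (S)-2-methoxy-2-phenylacetate ester F2 of the needed enantiomer, and LiOH hydrolysis returns 11.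

Step 12. What may go wrong: loss of alkene geometry in the ionising elimination, or a 1,2-hydride shift in the benzylic cation followed by skeletal rearrangement at C9 and C10. The fallback sets out from 12 and 16 and returns at 21. Aldehyde 12 is converted by KN(SiMe3)2 and PhNTf2 into the (E)-enol triflate F3, the enolate oxygen lying away from the quaternary C10. Bromide 16 is borylated (B2pin2, PdCl2(dppf), KOAc, dioxane) to the aryl pinacol boronate F4. Suzuki coupling of the two (Pd(OAc)2, SPhos, K3PO4, toluene–water) with retention of alkene geometry gives 21.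

Step 5. What may go wrong: slow methylene transfer to the ketone flanked by the quaternary C10 and the tertiary C8, with competing enolisation by the titanium reagent. The fallback sets out from 9 and returns at 10 by a Peterson olefination: addition of Me3SiCH2Li in the presence of CeCl3 gives the β-hydroxysilane F5, and KH in THF brings about syn-elimination to 10.

Further compounds
F1 | step 3 | racemic (2R,4R,4aR,8aS)-2,5,5,8a-tetramethyl-4-(phenylsulfonyl)octahydronaphthalen-1(2H)-one (one enantiomer drawn) | C[C@@H]1C[C@@H](S(=O)(=O)c3ccccc3)[C@@H]2C(C)(C)CCC[C@]2(C)C1=O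
F2 | step 3 | [(1R,2S,4aR,8aS)-2,5,5,8a-tetramethyldecahydronaphthalen-1-yl]methyl (S)-2-methoxy-2-phenylacetate | C[C@H]1CC[C@@H]2C(C)(C)CCC[C@]2(C)[C@@H]1COC(=O)[C@@H](OC)c1ccccc1
F3 | step 12 | (E)-[(2S,4aR,8aS)-2,5,5,8a-tetramethyloctahydronaphthalen-1(2H)-ylidene]methyl trifluoromethanesulfonate | C[C@H]1CC[C@@H]2C(C)(C)CCC[C@]2(C)/C1=C/OS(=O)(=O)C(F)(F)F
F4 | step 12 | 2,4,5-tris(prop-2-en-1-yloxy)-3-(4,4,5,5-tetramethyl-1,3,2-dioxaborolan-2-yl)benzaldehyde | O=Cc1cc(OCC=C)c(OCC=C)c(B2OC(C)(C)C(C)(C)O2)c1OCC=C
F5 | step 5 | (2S,4aR,8aS)-2,5,5,8a-tetramethyl-1-[(trimethylsilyl)methyl]decahydronaphthalen-1-ol (either C1 epimer) | C[C@H]1CC[C@@H]2C(C)(C)CCC[C@]2(C)C1(O)C[Si](C)(C)C
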